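Amounts first: the flask takes 0.17 M of substrate over 25 h, as epsilon did, but 1.00 equiv of coupling partner against 1.5 equiv, and the question is how much intermediate that gives, and when.

| flask | substrate | coupling partner | remark | time |
|---|---|---|---|---|
| epsilon | 0.17 M (fed, over 25 h) | 1.5 equiv | run made earlier; the fed solution adds 0.20 times the starting volume |  |
| flask | 0.17 M (fed, over 25 h) | 1.00 equiv | the fed solution adds 0.20 times the starting volume | 15 d |

epsilon run (percent of the substrate charged)

| time / h | intermediate / % | target / % | substrate / % |
|---|---|---|---|
| 6.00 | 3.7 | 0.5 | 19.9 |
| 12.0 | 10.4 | 2.1 | 35.0 |
| 20.0 | 20.3 | 6.1 | 52.0 |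
| 25.0 | 25.3 | 9.6 | 61.3 |
| 30.0 | 28.6 | 13.6 | 53.2 |
| 40.0 | 28.7 | 20.1 | 40.8 |

(each reading ± 0.3 percentage points)

- charges are per starting volume, the dose included; the dosed solution carries all of it
- on the list of suspects stand: substrate + coupling partner -> intermediate + by-product; intermediate <-> target; intermediate <-> isomer of the product; target -> over-reaction product; coupling partner -> decomposed reagent
- percentages count the whole charge, also what has not yet gone in

- the moment within 15 d at which there is most intermediate
- the amount of intermediate, in percent of the substrate charged, at that time
- earliest time at which at least nineteen twentieths of that best amount are there, in d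
- latest time at which they still are, in d

Intermediate peaks when coupling delivers what its onward steps remove. Substrate sees a pseudo-first-order constant proportional to the partner concentration, so for equal onward constants, and taken at the same hour, the peak height is reckoned to follow substrate on hand times partner left.

Epsilon's intermediate reads 28.6% and 28.7% at 30.0 h and 40.0 h, which puts its peak near 35.0 h, with substrate at about 46.6%. Its constant there reads 0.0265 h⁻¹, against 0.0540 h⁻¹ early in the dose, from substrate dosed minus substrate found. Corrected for dilution, that fall puts partner at about 77.8% of the substrate charge, a reading from scattered numbers. The coupling product Π, substrate times partner as shares of the substrate charge, therefore reads about 0.362 for epsilon. The partner balance then reads 12.6% of epsilon's partner charge as gone to decomposed reagent, a share assumed equal in the flask.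

The flask's coupled amount at that hour is reckoned to scale with partner charge and with the mean ratio of substrate on hand, which gives 40.5%. Its Π is then 0.279, and this reckoning puts the flask's peak at 22.1%.

The forecast, lower than this reckoning, says 20.7% at 1.43 d, open from 1.17 d to 1.79 d: “peaks near 34–35 h at about 20.7%, when coupling equals its loss”. The flask gives 22.0% at 1.52 d, open from 1.21 d to 1.95 d.

    substrate + coupling partner → intermediate + by-product (k = 0.260 M⁻¹ h⁻¹)
    intermediate ⇌ target (K = 2.80, k = 0.0410 h⁻¹)
    intermediate ⇌ isomer of the product (K = 2.20, k = 0.00780 h⁻¹)
    target → over-reaction product (k = 0.0150 h⁻¹)
    coupling partner → decomposed reagent (k = 0.00720 h⁻¹)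

In the flask at 1.23 d, substrate has a coupling half-life of 1.6 d, longer than the 0.70 d of intermediate by the forward rate of its step to target alone. At the best time, substrate stands at 58.6% against 22.0% of intermediate. The neighbour with 0.600 equiv of partner is reckoned the same way: coupled substrate comes to 27.3%, Π to 0.183, and the peak to 14.5%, where that flask gives 14.5%.

Readings and results are simulated for substances that don't exist; the scatter is artificial.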